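The rate constants are invented; the result is computed.

The trap in these flasks is to read the enzyme's speed off the charge, as if the substrates stayed at their charged levels.

common to all: free enzyme 6.6 × 10⁻⁴ mol%; time 1.0 h

| run | starting material | second substrate | remark |
|---|---|---|---|
| delta | 0.079 M | 1.10 equiv (fed, over 50 min) | all else is in the flask from the start; the feed brings no volume worth counting |
| zeta | 0.079 M | 1.10 equiv | everything together at the start |
| gamma | 0.079 M (fed, over 50 min) | 1.10 equiv | all else is in the flask from the start; the feed brings no volume worth counting |

    starting material + free enzyme ⇌ first complex (K1 = 2.61 M⁻¹, k1 = 59200 M⁻¹ s⁻¹)
    first complex → loaded enzyme + first product (k2 = 3430 s⁻¹)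
    second complex → free enzyme + target (k3 = 49.5 s⁻¹)
    target ⇌ isomer of the product (K4 = 2.9, k4 = 0.00108 s⁻¹)
    second substrate + loaded enzyme ⇌ second complex (K5 = 13 M⁻¹, k5 = 12300 M⁻¹ s⁻¹)

- the flask that comes out highest in amount of isomer of the product, in percent of the starting material charged; "all alike" if 1.5 percentage points covers them all (delta / zeta / gamma / all alike)
- amount of isomer of the product at the end, in percent of the starting material charged, delta
- amount of isomer of the product at the end, in percent of the starting material charged, zeta
- amount of isomer of the product at the end, in percent of the starting material charged, gamma

I reckon by waits, and I count each substrate as a fraction of the charge of starting material. One enzyme molecule needs 0.0202 s to release target from second complex. At a level of one charge it waits 0.0207 s for second substrate and 0.00163 s for starting material, counting only the bindings that go on and do not fall back. Each of these two waits stretches as one over its level. I leave out the 2.92 × 10⁻⁴ s that first complex needs to go on, which is shorter than the release. The sum at the start of zeta, 0.0406 s, is the turn time, the seconds one enzyme molecule needs for one round, and the loading divided by it is the fraction of the charge converted per second. Held at the charge, zeta would convert 58.5 % in 1.0 h, but that much conversion lowers both levels.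

My first way for zeta replaces each falling level by its mean, lowered by half of that conversion. The turn time becomes 0.0481 s and the conversion 49.4 %. My second way uses no mean: it sums the turn times along the run, and converting half of the charge in zeta takes 1.00 h. The two ways agree, so I trust the mean for zeta.

Target passes into isomer of the product with a lag of 11.5 min, and the isomer's share at balance is 74.4 %. For steady making, the isomer is that share of the conversion, cut by the lag over the time, so zeta gives 29.7 %.

In delta I take the mean delivered level of second substrate and subtract half of zeta's conversion as a first guess. The turn time is 0.0748 s, the conversion 31.8 %, and the isomer 19.1 %. In gamma the same step on starting material gives 0.0493 s, 48.2 % and 29.0 %. These two figures are rough: both lower the levels by zeta's conversion, and the conversion I reckon for delta is smaller than zeta's. I commit to zeta.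

The forecast names zeta, with 19.4 % for delta, 30.8 % for zeta and 27 % for gamma, reasoning that “the flask that makes target earliest and fastest” comes out highest.

The simulation gives zeta, with 19.4 % in delta, 30.7 % in zeta and 27.3 % in gamma, and zeta keeps 50.3 % of its starting material.

In delta at 0.500 h the readings give a turn time of 0.0603 s, of which the wait for second substrate is 63.4 % and the release 33.5 %, so the wait is longer than the release, and loaded enzyme, the resting state of delta at that moment, holds 63.1 % of the catalyst charged against 33.3 % in second complex. In the neighbour of delta with 1.90 equiv of second substrate, the end readings give a turn time of 0.0379 s, of which the wait for second substrate is 38.5 %, loaded enzyme holds 38.2 % of the catalyst charged, and the isomer of the product reaches 27.0 %.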